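## Retrosynthetic overview

- **Numbering (germacrane):** C3 and C10 are the enol-ether and quaternary carbons of the 2,3-dihydrofuran. C4 is the tertiary carbinol and C6 is CHOAc. C7/C11/C12/C8 are the β/α/C=O/γ carbons of the butenolide, C9 is the exocyclic =CH, and C13 is CH2OAc.
- **Feature the strategy rests on:** C9-C10(Me)(O)-C1-C2 and C3-C4(Me)(O)-C5-C6 are two copies of one (S)-2-methylmalate skeleton, so both are cut from (S)-citramalic acid. The C8=C9 enol-lactone alkene sits inside the nine-membered oxacycle (O, C3-C10) next to the quaternary C10, so it can come from an aldol addition followed by dehydration.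
- **Disconnections:** C8=C9 (E1cB of a C9 mesylate), then C8-C9 (intramolecular vinylogous aldol of a 2-silyloxyfuran on a C9 aldehyde), then O-C3 (cyclodehydration), then C2-C3 (Fukuyama coupling), then C6-C7 (Stille acylation of a β-stannylbutenolide).
- **Ring order:** butenolide (iodolactonisation of an allenoate), then 2,3-dihydrofuran, then the nine-membered oxacycle (the ten-membered carbocycle).

Key step: step 22

Remark: (S)-citramalic acid is taken as purchasable in enantiopure form. Compounds 27-30 are carried as C8/C9 epimer mixtures and are written without configuration at these two centres.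

## Route

**Step 1**
Reactants: 1 (S)-citramalic acid
Product: 2 2-[(4S)-2,2,4-trimethyl-5-oxo-1,3-dioxolan-4-yl]acetic acid
Conditions: 2,2-dimethoxypropane, p-TsOH·H2O (cat.), CH2Cl2, rt
Reagents that add atoms: 2,2-dimethoxypropane COC(C)(C)OC
Why: Acid-catalysed ketal exchange prefers the five-membered dioxolanone built from the tertiary hydroxyl and the adjacent carboxyl, which leaves the CH2CO2H arm free and does not touch the quaternary centre.

**Step 2**
Reactants: 2 dioxolanone acid
Product: 3 (5S)-5-(2-hydroxyethyl)-2,2,5-trimethyl-1,3-dioxolan-4-one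
Conditions: BH3·THF, THF, -10 °C to rt; MeOH quench, neutral cold work-up
Reagents that add atoms: none
Why: Chemoselective borane reduction takes a free carboxylic acid much faster than the dioxolanone ester, and the neutral work-up keeps the new primary alcohol from translactonising.

**Step 3**
Reactants: 3 primary alcohol
Product: 4 (5S)-5-(2-iodoethyl)-2,2,5-trimethyl-1,3-dioxolan-4-one (unit C9-C10-C1-C2)
Conditions: I2, PPh3, imidazole, CH2Cl2, 0 °C
Reagents that add atoms: iodine II
Why: The Appel-type (Garegg-Samuelsson) iodination is imidazole-buffered, so the hydroxyl is displaced before it can attack the dioxolanone carbonyl.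

**Step 4**
Reactants: 4 dioxolanone iodide
Product: 5 methyl (2S)-2-hydroxy-4-iodo-2-methylbutanoate
Conditions: K2CO3 (0.2 equiv), MeOH, 0 °C, short contact; pH 7 buffer
Reagents that add atoms: methanol CO
Why: Base-catalysed transesterification of the activated dioxolanone (irreversible through loss of acetone) is done on this small fragment, because the same alkoxide treatment after fragment union would bring base to the acidic butenolide γ-CH2 beside a C3 ketone, and the cold catalytic conditions leave the primary iodide alone.

**Step 5**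
Reactants: 5 hydroxy ester iodide
Product: 6 methyl (2S)-4-iodo-2-methyl-2-(trimethylsilyloxy)butanoate
Conditions: TMSOTf, 2,6-lutidine, CH2Cl2, -78 to 0 °C
Reagents that add atoms: trimethylsilyl triflate C[Si](C)(C)OS(=O)(=O)C(F)(F)F
Why: Triflate silylation of the tertiary alcohol; TMS masks the proton during zinc insertion and can later be removed while TES and TBS ethers stay.

**Step 6**
Reactants: 2 dioxolanone acid
Product: 7 2-[(4S)-2,2,4-trimethyl-5-oxo-1,3-dioxolan-4-yl]acetyl chloride (unit C3-C4-C5-C6, COCl = C6)
Conditions: (COCl)2, DMF (cat.), CH2Cl2, 0 °C to rt; used crude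
Reagents that add atoms: oxalyl chloride O=C(Cl)C(=O)Cl
Why: Vilsmeier-catalysed acid chloride formation gives only gaseous by-products, so 7 can be taken on without base or chromatography.

**Step 7**
Reactants: 8 but-2-yne-1,4-diol
Product: 9 4-(tert-butyldimethylsilyloxy)but-2-yn-1-ol
Conditions: TBSCl (1 equiv), imidazole, 8 (3 equiv), THF/DMF, 0 °C to rt
Reagents that add atoms: tert-butyldimethylsilyl chloride CC(C)(C)[Si](C)(C)Cl
Why: Statistical monosilylation of a symmetrical diol used in excess, with the unreacted diol removed by aqueous washing.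

**Step 8**
Reactants: 9 mono-TBS ether
Product: 10 4-(tert-butyldimethylsilyloxy)but-2-ynyl methyl carbonate
Conditions: ClCO2Me, pyridine, CH2Cl2, 0 °C
Reagents that add atoms: methyl chloroformate COC(=O)Cl
Why: O-acylation with a chloroformate installs the propargylic leaving group needed for oxidative addition.

**Step 9**
Reactants: 10 propargylic carbonate
Product: 11 methyl 2-[(tert-butyldimethylsilyloxy)methyl]buta-2,3-dienoate
Conditions: Pd(OAc)2 (2 mol %), PPh3 (8 mol %), CO (5 bar), MeOH, 40 °C
Reagents that add atoms: carbon monoxide [C-]#[O+]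
Why: In this Pd-catalysed carbonylation of a propargylic carbonate, Pd(0) ionises the carbonate in SN2' fashion to an allenylpalladium methoxide, CO inserts and the released methoxide ends as the ester, which places the new carboxyl carbon (C12) on the carbon bearing CH2OTBS.

**Step 10**
Reactants: 11 allenoate
Product: 12 3-[(tert-butyldimethylsilyloxy)methyl]-4-iodofuran-2(5H)-one
Conditions: I2, MeCN (dry), rt, dark
Reagents that add atoms: iodine II
Why: In this iodolactonisation of a 2,3-allenoate, iodine takes the central allene carbon (C7), the ester carbonyl oxygen closes on the CH2 terminus (C8) and iodide demethylates the oxonium ion, so the β-iodobutenolide forms without acid and the TBS ether survives.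

**Step 11**
Reactants: 12 β-iodobutenolide
Product: 13 3-[(tert-butyldimethylsilyloxy)methyl]-4-(trimethylstannyl)furan-2(5H)-one
Conditions: (Me3Sn)2, Pd(PPh3)4 (5 mol %), toluene, 80 °C
Reagents that add atoms: hexamethylditin C[Sn](C)(C)[Sn](C)(C)C
Why: Pd-catalysed stannylation of an alkenyl iodide; tin is chosen over zinc or magnesium because the C7-metal bond of a β-metallated butenolide lies antiperiplanar to the ring C8-O bond, so an electropositive metal would open the ring to the allenoate, whereas the C-Sn bond is inert.

**Step 12**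
Reactants: 13 β-stannylbutenolide; 7 acid chloride
Product: 14 (4S)-C6 ketone: (5S)-5-{2-[4-(TBSOCH2)-5-oxo-2,5-dihydrofuran-3-yl]-2-oxoethyl}-2,2,5-trimethyl-1,3-dioxolan-4-one
Conditions: Pd2(dba)3·CHCl3 (5 mol %), P(2-furyl)3 (20 mol %), THF, 50 °C
Reagents that add atoms: none
Why: The Stille acylation (acid chloride plus alkenylstannane) forms C6-C7 under neutral conditions, so the new ketone, which carries the C4 oxygen in its β-position, never meets a base that could eliminate it.

**Step 13**
Reactants: 14 C6 ketone
Product: 15 (4S,6S)-carbinol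
Conditions: (R)-Me-CBS (0.3 equiv), BH3·SMe2, CH2Cl2/toluene, -40 °C; MeOH at -40 °C; crude product taken on at once
Reagents that add atoms: none
Why: In this CBS reduction the fully substituted butenolide carbon C7 is the large group and the C5 methylene the small one, so the (R)-oxazaborolidine delivers hydride in the sense that turns acetophenone into (S)-1-phenylethanol, should set (6S) under reagent control, and favours 1,2- over conjugate reduction at low temperature.

**Step 14**
Reactants: 15 (6S)-carbinol
Product: 16 (4S,6S)-C6 TBS ether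
Conditions: TBSOTf, 2,6-lutidine, CH2Cl2, -78 to 0 °C
Reagents that add atoms: tert-butyldimethylsilyl triflate CC(C)(C)[Si](C)(C)OS(=O)(=O)C(F)(F)F
Why: Triflate silylation at low temperature outruns attack of the C6 hydroxyl on the dioxolanone carbonyl (γ-lactone formation), and 2,6-lutidine is too weak to enolise the butenolide.

**Step 15**
Reactants: 16 C6 TBS ether
Product: 17 S-ethyl (2S,4S)-4-(TBSO)-4-[4-(TBSOCH2)-5-oxo-2,5-dihydrofuran-3-yl]-2-hydroxy-2-methylbutanethioate
Conditions: AlMe3, EtSH, CH2Cl2, 0 °C to rt; Rochelle salt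
Reagents that add atoms: ethanethiol CCS
Why: Acyl substitution by an aluminium thiolate opens the activated dioxolanone with loss of acetone under non-basic conditions, and any opening of the butenolide corrects itself because a Z-γ-hydroxy enoyl thioester recloses.

**Step 16**
Reactants: 17 α-hydroxy thioester
Product: 18 S-ethyl (2S,4S)-thioester with C4-OTES, C6-OTBS and C13-OTBS
Conditions: TESOTf, 2,6-lutidine, CH2Cl2, 0 °C
Reagents that add atoms: triethylsilyl triflate CC[Si](CC)(CC)OS(=O)(=O)C(F)(F)F
Why: Triflate silylation reaches the hindered tertiary hydroxyl, and TES is small enough to go on yet stable enough to last until step 24.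

**Step 17**
Reactants: 6 TMS-protected iodide; 18 thioester
Product: 20 (4S,6S,10S)-C3 ketone carrying the full carbon chain (C9 methyl ester; C10-OTMS; C4-OTES; C6-OTBS; C13-OTBS), via alkylzinc iodide 19 (not isolated)
Conditions: 6, Zn dust (BrCH2CH2Br, TMSCl activation), THF, 35 °C; then 18, PdCl2(PPh3)2 (10 mol %), toluene, rt
Reagents that add atoms: none
Why: In the Fukuyama coupling Pd(0) inserts into the acyl-S bond and the mild alkylzinc iodide transfers C2, so the C2-C3 ketone forms while ester, butenolide and silyl ethers, and the product ketone itself, are left alone.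

**Step 18**
Reactants: 20 C3 ketone
Product: 21 (4S,6S,10S)-γ-hydroxy ketone (free C10-OH)
Conditions: PPTS (0.1 equiv), MeOH/CH2Cl2, 0 °C
Reagents that add atoms: none
Why: Mild acid-catalysed methanolysis distinguishes the TMS ether from the far more stable tertiary TES ether and the two TBS ethers, and no base is involved.

**Step 19**
Reactants: 21 γ-hydroxy ketone
Product: 23 (4S,6S,10S)-2,3-dihydrofuran methyl ester, via cyclic hemiketal 22 (not isolated)
Conditions: PPTS (cat.), toluene, 4 Å MS, 80 °C
Reagents that add atoms: none
Why: In this acid-catalysed cyclodehydration of a γ-hydroxy ketone the C10 hydroxyl adds to C3 and water is lost; C4 is quaternary, which leaves C2 as the only site for proton loss, and the sieves pull the equilibrium to the C2=C3 enol ether.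

**Step 20**
Reactants: 23 dihydrofuran methyl ester
Product: 24 2-(triisopropylsilyloxy)furan methyl ester
Conditions: TIPSOTf, Et3N, CH2Cl2, 0 °C; Et3N-deactivated silica
Reagents that add atoms: triisopropylsilyl triflate CC(C)[Si](C(C)C)(C(C)C)OS(=O)(=O)C(F)(F)F
Why: Soft enolisation (silyl triflate and tertiary amine) removes a C8 proton and aromatises the butenolide to the 2-silyloxyfuran, which hides the lactone carbonyl from hydride and arms C8 as a nucleophile, while the C9 ester has no α-hydrogen.

**Step 21**
Reactants: 24 silyloxyfuran methyl ester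
Product: 25 silyloxyfuran C9 aldehyde (cyclisation substrate)
Conditions: DIBAL-H (1.1 equiv), toluene, -78 °C; Rochelle salt
Reagents that add atoms: none
Why: In this partial DIBAL-H reduction of an ester the α-oxygen on the quaternary C10 chelates aluminium and holds the reduction at the aldehyde level until work-up, and the ester is the only reducible carbonyl left.

**Step 22**
Reactants: 25 silyloxyfuran aldehyde
Product: 27 bridged aldol adduct (free C9-OH; C8/C9 epimers), via tetrabutylammonium furanolate 26 (not isolated)
Conditions: TBAT (1.1 equiv), THF, -78 to -30 °C, 25 added by syringe pump (final ca. 1 mM); AcOH/THF at -78 °C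
Reagents that add atoms: none
Why: Proposed new method: fluoride from TBAT attacks the TIPS silicon of 25 and frees the 2-furanolate 26, whose C8 adds to the C9 aldehyde to form the C8-C9 bond; because i-Pr3SiF cannot re-silylate an alkoxide, a full equivalent of fluoride is used and the aldolate is protonated cold, which leaves C9-OH as the only free hydroxyl for step 23. The closest known reactions are the intermolecular fluoride- or Lewis-acid-promoted vinylogous Mukaiyama aldol of 2-silyloxyfurans, the silylative intramolecular vinylogous aldol of butenolide aldehydes that closes five- to seven-membered rings, and vinylogous aldol macrocyclisations of silyl dienolates; closure of a medium ring in this way has no precedent. The new ring is the nine-membered oxacycle O-C3-C4-C5-C6-C7-C8-C9-C10, closed 9-exo-trig on the carbonyl (10-exo-trig if counted round the carbocycle C1-C10), and the preformed dihydrofuran ties C3 to C10 so that fewer rotors must be frozen. C8 and C9 are new stereocentres set only by the ring conformation, and neither needs control because both become sp2 in step 26. γ- over α-attack is secured by the fully substituted C11, cyclisation over oligomerisation by slow addition at high dilution, and the six-membered alternative (C8 on C3) is excluded because C3 is now an enol-ether carbon. The absence of acid spares the enol ether, the aldehyde cannot enolise, and the C13 silyl ether is too poor a leaving group to be expelled by the furanolate.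

**Step 23**
Reactants: 27 aldol adduct
Product: 28 C9 mesylate (silyl ethers retained)
Conditions: MsCl, Et3N, CH2Cl2, -30 °C, short contact
Reagents that add atoms: methanesulfonyl chloride CS(=O)(=O)Cl
Why: Mesylation through sulfene is insensitive to the neopentyl surroundings of the only free hydroxyl, and low temperature keeps triethylamine from starting the elimination early.

**Step 24**
Reactants: 28 silylated mesylate
Product: 29 C9 mesylate 4,6,13-triol
Conditions: HF·pyridine, pyridine (large excess), THF, 0 °C to rt, polypropylene vessel; pH 7 buffer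
Reagents that add atoms: none
Why: Fluoride desilylation in a pyridine-buffered medium is too weakly basic to eliminate the mesylate and is kept as weakly acidic as possible for the enol ether, and since C8 is still sp3 the freed C6 hydroxyl faces an ordinary butenolide and not an enol lactone.

**Step 25**
Reactants: 29 triol mesylate
Product: 30 C9 mesylate 6,13-diacetate (C4-OH free)
Conditions: Ac2O, pyridine, DMAP (cat.), CH2Cl2, 0 °C
Reagents that add atoms: acetic anhydride CC(=O)OC(C)=O
Why: DMAP-catalysed acetylation takes the primary and secondary hydroxyls quickly, while the tertiary C4 hydroxyl does not react under these conditions.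

**Step 26**
Reactants: 30 diacetate mesylate
Product: 31 target CNP0144020.1, (4S,6S,10S,8E)
Conditions: DBU (1.5 equiv), CH2Cl2, -20 to 0 °C
Reagents that add atoms: none
Why: In this E1cB elimination DBU removes the vinylogously acidic C8-H and the furanolate expels the far better leaving group (C9 mesylate rather than C13 acetate), both C8/C9 epimers converge, and the nine-membered ring accepts only the alkene with C7 and C10 cis, which is the (E)-enol lactone.

## Compound list

1 | (S)-citramalic acid | C[C@](O)(CC(=O)O)C(=O)O | starting material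
2 | 2-[(4S)-2,2,4-trimethyl-5-oxo-1,3-dioxolan-4-yl]acetic acid | C[C@@]1(CC(=O)O)OC(C)(C)OC1=O | intermediate
3 | (5S)-5-(2-hydroxyethyl)-2,2,5-trimethyl-1,3-dioxolan-4-one | C[C@@]1(CCO)OC(C)(C)OC1=O | intermediate
4 | (5S)-5-(2-iodoethyl)-2,2,5-trimethyl-1,3-dioxolan-4-one | C[C@@]1(CCI)OC(C)(C)OC1=O | intermediate
5 | methyl (2S)-2-hydroxy-4-iodo-2-methylbutanoate | COC(=O)[C@@](C)(O)CCI | intermediate
6 | methyl (2S)-4-iodo-2-methyl-2-(trimethylsilyloxy)butanoate | COC(=O)[C@@](C)(O[Si](C)(C)C)CCI | intermediate
7 | 2-[(4S)-2,2,4-trimethyl-5-oxo-1,3-dioxolan-4-yl]acetyl chloride | C[C@@]1(CC(=O)Cl)OC(C)(C)OC1=O | intermediate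
8 | but-2-yne-1,4-diol | OCC#CCO | starting material
9 | 4-(tert-butyldimethylsilyloxy)but-2-yn-1-ol | OCC#CCO[Si](C)(C)C(C)(C)C | intermediate
10 | 4-(tert-butyldimethylsilyloxy)but-2-ynyl methyl carbonate | COC(=O)OCC#CCO[Si](C)(C)C(C)(C)C | intermediate
11 | methyl 2-[(tert-butyldimethylsilyloxy)methyl]buta-2,3-dienoate | C=C=C(CO[Si](C)(C)C(C)(C)C)C(=O)OC | intermediate
12 | 3-[(tert-butyldimethylsilyloxy)methyl]-4-iodofuran-2(5H)-one | O=C1OCC(I)=C1CO[Si](C)(C)C(C)(C)C | intermediate
13 | 3-[(tert-butyldimethylsilyloxy)methyl]-4-(trimethylstannyl)furan-2(5H)-one | O=C1OCC([Sn](C)(C)C)=C1CO[Si](C)(C)C(C)(C)C | intermediate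
14 | (4S)-C6 ketone (dioxolanone, butenolide) | C[C@@]1(CC(=O)C2=C(CO[Si](C)(C)C(C)(C)C)C(=O)OC2)OC(C)(C)OC1=O | intermediate
15 | (4S,6S)-C6 carbinol | C[C@@]1(C[C@H](O)C2=C(CO[Si](C)(C)C(C)(C)C)C(=O)OC2)OC(C)(C)OC1=O | intermediate
16 | (4S,6S)-C6 TBS ether | C[C@@]1(C[C@H](O[Si](C)(C)C(C)(C)C)C2=C(CO[Si](C)(C)C(C)(C)C)C(=O)OC2)OC(C)(C)OC1=O | intermediate
17 | (4S,6S)-S-ethyl thioester, free C4-OH | CCSC(=O)[C@@](C)(O)C[C@@H](C1=C(CO[Si](C)(C)C(C)(C)C)C(=O)OC1)O[Si](C)(C)C(C)(C)C | intermediate
18 | (4S,6S)-S-ethyl thioester, C4-OTES | CCSC(=O)[C@@](C)(O[Si](CC)(CC)CC)C[C@@H](C1=C(CO[Si](C)(C)C(C)(C)C)C(=O)OC1)O[Si](C)(C)C(C)(C)C | intermediate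
19 | alkylzinc iodide from 6 (not isolated) | COC(=O)[C@@](C)(O[Si](C)(C)C)CC[Zn]I | intermediate
20 | (4S,6S,10S)-C3 ketone, C9 methyl ester, C10-OTMS | COC(=O)[C@@](C)(O[Si](C)(C)C)CCC(=O)[C@@](C)(O[Si](CC)(CC)CC)C[C@@H](C1=C(CO[Si](C)(C)C(C)(C)C)C(=O)OC1)O[Si](C)(C)C(C)(C)C | intermediate
21 | (4S,6S,10S)-γ-hydroxy ketone | COC(=O)[C@@](C)(O)CCC(=O)[C@@](C)(O[Si](CC)(CC)CC)C[C@@H](C1=C(CO[Si](C)(C)C(C)(C)C)C(=O)OC1)O[Si](C)(C)C(C)(C)C | intermediate
22 | cyclic C3 hemiketal (not isolated, C3 epimers) | COC(=O)[C@]1(C)CCC(O)(O1)[C@@](C)(O[Si](CC)(CC)CC)C[C@@H](C2=C(CO[Si](C)(C)C(C)(C)C)C(=O)OC2)O[Si](C)(C)C(C)(C)C | intermediate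
23 | (4S,6S,10S)-2,3-dihydrofuran methyl ester | COC(=O)[C@]1(C)CC=C(O1)[C@@](C)(O[Si](CC)(CC)CC)C[C@@H](C2=C(CO[Si](C)(C)C(C)(C)C)C(=O)OC2)O[Si](C)(C)C(C)(C)C | intermediate
24 | 2-(triisopropylsilyloxy)furan methyl ester | COC(=O)[C@]1(C)CC=C(O1)[C@@](C)(O[Si](CC)(CC)CC)C[C@@H](c2coc(O[Si](C(C)C)(C(C)C)C(C)C)c2CO[Si](C)(C)C(C)(C)C)O[Si](C)(C)C(C)(C)C | intermediate
25 | 2-(triisopropylsilyloxy)furan C9 aldehyde | O=C[C@]1(C)CC=C(O1)[C@@](C)(O[Si](CC)(CC)CC)C[C@@H](c2coc(O[Si](C(C)C)(C(C)C)C(C)C)c2CO[Si](C)(C)C(C)(C)C)O[Si](C)(C)C(C)(C)C | intermediate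
26 | tetrabutylammonium 2-furanolate aldehyde (not isolated) | O=C[C@]1(C)CC=C(O1)[C@@](C)(O[Si](CC)(CC)CC)C[C@@H](c2coc([O-])c2CO[Si](C)(C)C(C)(C)C)O[Si](C)(C)C(C)(C)C.CCCC[N+](CCCC)(CCCC)CCCC | intermediate
27 | bridged aldol adduct, free C9-OH (C8/C9 epimers) | OC1C2OC(=O)C(CO[Si](C)(C)C(C)(C)C)=C2[C@@H](O[Si](C)(C)C(C)(C)C)C[C@](C)(O[Si](CC)(CC)CC)C2=CC[C@]1(C)O2 | intermediate
28 | C9 mesylate, silyl ethers retained | CS(=O)(=O)OC1C2OC(=O)C(CO[Si](C)(C)C(C)(C)C)=C2[C@@H](O[Si](C)(C)C(C)(C)C)C[C@](C)(O[Si](CC)(CC)CC)C2=CC[C@]1(C)O2 | intermediate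
29 | C9 mesylate 4,6,13-triol | CS(=O)(=O)OC1C2OC(=O)C(CO)=C2[C@@H](O)C[C@](C)(O)C2=CC[C@]1(C)O2 | intermediate
30 | C9 mesylate 6,13-diacetate | CS(=O)(=O)OC1C2OC(=O)C(COC(C)=O)=C2[C@@H](OC(C)=O)C[C@](C)(O)C2=CC[C@]1(C)O2 | intermediate
31 | CNP0144020.1, (4S,6S,10S,8E) | CC(=O)OCC1=C2/C(=C\[C@]3(C)CC=C(O3)[C@@](C)(O)C[C@@H]2OC(C)=O)OC1=O | target

## Step count and risks

Total step count: 26.
Longest linear sequence: 20 steps (8 to 31, steps 7-26).

**Steps most likely to fail**

1. **Step 22 (ring closure).**
   - What may go wrong: transannular strain may make closure slower than proton transfer to the furanolate or intermolecular aldol addition. The unsilylated aldolate may also reopen by retro-aldol cleavage before the quench.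
   - Basis of the fallback: it keeps the C8-C9 bond but changes the activation to known chemistry. That chemistry is electrophilic bromination of a 2-silyloxyfuran at C5, followed by a samarium(II)-mediated intramolecular Reformatsky-type aldol, a method established for medium rings.
   - Course of the fallback: it sets out from 25. With NBS (1.0 equiv, THF, -78 °C) this should give the C8-bromobutenolide aldehyde F1, because the silyloxyfuran is far more nucleophilic than the dihydrofuran enol ether. Slow addition of F1 to SmI2 (2.2 equiv, THF, -78 °C, high dilution) reduces the C8-Br bond to a samarium(III) furanolate. The oxophilic metal also binds the aldehyde, so the closure is templated and the aldolate is held as a chelate. Protonation returns to the route at 27.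

2. **Step 12 (Stille acylation).**
   - What may go wrong: transmetalation from the hindered, electron-poor stannane may be so slow that protodestannylation, decarbonylation of the acylpalladium species or ketene formation from the acid chloride takes over.
   - Course of the fallback: it replaces acyl cross-coupling by carbonyl addition and sets out from 3 and 12. Dess-Martin oxidation of 3 (NaHCO3-buffered) should give the aldehyde 2-[(4S)-2,2,4-trimethyl-5-oxo-1,3-dioxolan-4-yl]acetaldehyde F2. Nozaki-Hiyama-Kishi coupling of F2 with iodide 12 (CrCl2, NiCl2 cat., DMF, rt) gives the C6 allylic alcohol as an epimer mixture F3. This is oxidised without delay (Dess-Martin periodinane) and rejoins the route at 14, where step 13 sets C6.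

3. **Step 17 (Fukuyama coupling).**
   - What may go wrong: oxidative addition into the thioester next to the fully substituted, silyloxy-bearing C4 may be sluggish, so the zinc reagent is lost to protonation or homocoupling.
   - Course of the fallback: it sets out from 18 and 6. Fukuyama reduction of 18 (Et3SiH, Pd/C, acetone) should give the (4S,6S)-C3 aldehyde F4. A cobalt-catalysed alkylchromium addition of iodide 6 (CrCl2, cobalt phthalocyanine cat., DMF) to F4 gives the C3 carbinol as an epimer mixture F5. Prompt buffered Dess-Martin oxidation of F5 rejoins the route at 20.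

## Further compounds

F1 | step 22 | C8-bromobutenolide aldehyde (C8 epimers) | O=C[C@]1(C)CC=C(O1)[C@@](C)(O[Si](CC)(CC)CC)C[C@@H](C2=C(CO[Si](C)(C)C(C)(C)C)C(=O)OC2Br)O[Si](C)(C)C(C)(C)C
F2 | step 12 | 2-[(4S)-2,2,4-trimethyl-5-oxo-1,3-dioxolan-4-yl]acetaldehyde | C[C@@]1(CC=O)OC(C)(C)OC1=O
F3 | step 12 | C6 allylic alcohol, epimer mixture at C6 | C[C@@]1(CC(O)C2=C(CO[Si](C)(C)C(C)(C)C)C(=O)OC2)OC(C)(C)OC1=O
F4 | step 17 | (4S,6S)-C3 aldehyde | O=C[C@@](C)(O[Si](CC)(CC)CC)C[C@@H](C1=C(CO[Si](C)(C)C(C)(C)C)C(=O)OC1)O[Si](C)(C)C(C)(C)C
F5 | step 17 | C3 carbinol, epimer mixture at C3 | COC(=O)[C@@](C)(O[Si](C)(C)C)CCC(O)[C@@](C)(O[Si](CC)(CC)CC)C[C@@H](C1=C(CO[Si](C)(C)C(C)(C)C)C(=O)OC1)O[Si](C)(C)C(C)(C)C
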